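**Retrosynthetic overview**

1. The target is a (4R)-4-aryl-3,4-dihydrocoumarin (chroman-2-one numbering O1, C2, C3, C4, C4a, C5–C8, C8a; ring A = benzo ring, ring B = lactone, ring C = guaiacyl ring on C4, ring D = guaiacyl ring of the styryl arm). The last cuts are the three silyl ethers and the C5–vinyl bond (Heck reaction with a protected 4-vinylguaiacol).
2. Key disconnection: the O1–C2(=O) unit of ring B is one molecule of CO2 placed between the C3 methylene and ring-A carbon C8a. A C3 alkylzinc takes up CO2 (C3–C2), and the carboxylate oxygen is then joined to C8a by copper-catalysed C–O coupling at a C8a–Br bond (O1–C8a), in the same flask.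
3. Enabling feature: C8a and C5 are the two ring-A carbons ortho to C4a, both meta to the C7 oxygen. In a 2,6-dibromo-4-silyloxyphenyl precursor they are interchangeable by rotation about C4–C4a, so either bromine can take the carboxylate oxygen through a six-membered closure and the other is left at C5 as the handle for the styryl arm.
4. The C4 stereocentre and the C3 handle come from one enantioselective Cu/Pd arylboration of the same protected 4-vinylguaiacol with a 2,6-dibromoaryl iodide and B2pin2. The target is thus assembled from 3,5-dibromophenol, two molecules of 4-vinylguaiacol and CO2.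
5. Ring order: rings A, C and D are bought as arenes; ring B is the only ring made, and it is closed in the key step.

Key step: step 7

Remark on the chemistry: the sense of induction of the arylboration cannot be fixed on paper; it is assumed that one antipode of the ligand gives the (R)-boronate, to be confirmed at the alcohol stage, and the other antipode is used if not.

**Route**

Step 1
Reactants: 1 3,5-dibromophenol
Product: 2 (3,5-dibromophenoxy)triisopropylsilane
Conditions: i-Pr3SiCl (1.1 equiv), imidazole (2.2 equiv), DMF, rt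
Reagents that add atoms: chlorotriisopropylsilane (TIPSCl), CC(C)[Si](Cl)(C(C)C)C(C)C
Why: Silyl ether formation (O-silylation of a phenol); the bulky TIPS group is chosen because it shields the positions next to oxygen in step 2 and is stable to the later organometallic steps.

Step 2
Reactants: 2 (3,5-dibromophenoxy)triisopropylsilane
Product: 4 (3,5-dibromo-4-iodophenoxy)triisopropylsilane, via aryllithium 3 (not isolated)
Conditions: LiN(i-Pr)2 (1.1 equiv), THF, −78 °C, 1 h; then I2 (1.2 equiv), −78 °C → rt; aq. Na2S2O3 work-up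
Reagents that add atoms: iodine, II
Why: Deprotonative lithiation–iodination: LiN(i-Pr)2 removes the most acidic ring proton, the one between the two bromine atoms (an amide base gives no bromine–lithium exchange and the TIPS group blocks the sites next to oxygen), and the aryllithium is quenched with iodine, as established for 1,3-dibromoarenes.

Step 3
Reactants: 5 2-methoxy-4-vinylphenol (4-vinylguaiacol)
Product: 6 (4-ethenyl-2-methoxyphenoxy)triisopropylsilane
Conditions: i-Pr3SiCl (1.1 equiv), imidazole (2.2 equiv), DMF, 0 °C → rt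
Reagents that add atoms: chlorotriisopropylsilane (TIPSCl), CC(C)[Si](Cl)(C(C)C)C(C)C
Why: Silyl ether formation (O-silylation of a phenol), giving the one styrene that serves both as the source of ring C with C4 and C3 (step 4) and as the source of ring D with the vinyl bridge (step 8).

Step 4
Reactants: 4 (3,5-dibromo-4-iodophenoxy)triisopropylsilane; 6 (4-ethenyl-2-methoxyphenoxy)triisopropylsilane
Product: 7 2-{(2R)-2-[2,6-dibromo-4-(triisopropylsilyloxy)phenyl]-2-[3-methoxy-4-(triisopropylsilyloxy)phenyl]ethyl}-4,4,5,5-tetramethyl-1,3,2-dioxaborolane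
Conditions: B2pin2 (1.3 equiv), CuCl (10 mol %), (R)-[2-(tert-butylsulfinyl)phenyl]diphenylphosphine (12 mol %), PdCl2(dppf) (3 mol %), LiOt-Bu (1.5 equiv), toluene/THF, 0 °C → rt
Reagents that add atoms: bis(pinacolato)diboron, CC1(C)OB(OC1(C)C)B1OC(C)(C)C(C)(C)O1
Why: Enantioselective Cu/Pd-cocatalysed arylboration (borylarylation) of a vinylarene: the chiral L*Cu–Bpin species adds syn across the styrene with boron at the terminal carbon, the ligand choosing the alkene face and thereby setting the future C4 as (R), and the benzylic copper is handed over stereospecifically to the arylpalladium iodide formed selectively at the C–I bond of 4, the two flanking C–Br bonds being far slower in oxidative addition.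

Step 5
Reactants: 7 the (R)-boronate of step 4
Product: 8 (2R)-2-[2,6-dibromo-4-(triisopropylsilyloxy)phenyl]-2-[3-methoxy-4-(triisopropylsilyloxy)phenyl]ethan-1-ol
Conditions: NaBO3·4H2O (4 equiv), THF/H2O (1:1), rt
Reagents that add atoms: sodium perborate tetrahydrate (NaBO3·4H2O), [Na+].[Na+].O[B-]1(O)OO[B-](O)(O)OO1
Why: Oxidation of a primary alkylboronic ester to the alcohol (1,2-shift of the alkyl group from boron to peroxide oxygen), mild enough for aryl silyl ethers and aryl bromides and without contact with the stereocentre.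

Step 6
Reactants: 8 the (R)-alcohol of step 5
Product: 9 {3,5-dibromo-4-[(1R)-2-iodo-1-[3-methoxy-4-(triisopropylsilyloxy)phenyl]ethyl]phenoxy}triisopropylsilane
Conditions: PPh3 (1.3 equiv), imidazole (1.5 equiv), I2 (1.3 equiv), CH2Cl2, 0 °C → rt, dark
Reagents that add atoms: iodine, II
Why: Appel-type iodination: the alkoxyphosphonium is displaced by iodide in an SN2 reaction at the primary carbon, run cold in a non-ionising solvent so that the electron-rich aryl group does not migrate, and the stereocentre is not a reacting centre.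

Step 7
Reactants: 9 the (R)-iodide of step 6
Product: 12 (4R)-5-bromo-4-[3-methoxy-4-(triisopropylsilyloxy)phenyl]-7-(triisopropylsilyloxy)-3,4-dihydro-2H-chromen-2-one, via alkylzinc iodide 10 (not isolated), via iodozinc carboxylate 11 (not isolated)
Conditions: Zn dust (3 equiv, activated with BrCH2CH2Br/Me3SiCl), LiCl (1.5 equiv), THF, 40 °C; solution decanted from excess Zn into CuI (10 mol %), 1,10-phenanthroline (12 mol %), DMF under CO2 (1 atm), 50 °C, then 110 °C
Reagents that add atoms: carbon dioxide, O=C=O
Why: Proposed new method: zinc inserts into the primary C–I bond of 9 (Zn/LiCl leaves aryl C–Br bonds alone) to give 10; transfer of the alkyl group to phenanthroline-ligated monovalent copper and insertion of CO2 into the C3–Cu bond (backed up by the direct LiCl/DMF-promoted carboxylation of 10) makes the C3–C2 bond and gives carboxylate 11, and on heating the copper carboxylate adds oxidatively to the flanking C8a–Br bond and reductively eliminates the O1–C8a bond, the CuBr released being returned to the cycle by exchange with zinc carboxylate. The closest known reaction types are the carboxylation of alkylzinc halides with CO2 (Ni- or Pd-catalysed, or LiCl-promoted), the copper-catalysed carboxylation of alkylboranes and the copper-mediated intramolecular O-arylation of carboxylates by ortho-haloarenes (Ullmann–Hurtley lactonisation); only their merger into one catalytic carboxylative lactonisation is new. Ring B closes as the six-membered lactone by attack of the carboxylate oxygen on C8a through a seven-membered cupracycle (a 6-exo closure onto the arene), whereas direct C3–C8a coupling would give a four-membered ring and is outrun by CO2 capture at 50 °C before the mixture is heated. No stereocentre is created: C4, set in step 4, is β to zinc and to the new carbonyl group and is not deprotonated by the weakly basic zinc and copper carboxylates, so it is carried through unchanged. The selectivities needed are C(sp3)–I over C(sp2)–Br in the zinc insertion, secured by the reactivity gap between a primary alkyl iodide and an electron-rich aryl bromide, and a single C–O coupling on a dibromoarene, secured because the two bromines are equivalent by rotation about C4–C4a and only one carboxylate is tethered, which leaves the other bromine at C5.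

Step 8
Reactants: 12 the (4R)-bromolactone of step 7; 6 (4-ethenyl-2-methoxyphenoxy)triisopropylsilane
Product: 13 (4R)-4-[3-methoxy-4-(triisopropylsilyloxy)phenyl]-5-{(E)-2-[3-methoxy-4-(triisopropylsilyloxy)phenyl]ethenyl}-7-(triisopropylsilyloxy)-3,4-dihydro-2H-chromen-2-one
Conditions: 6 (1.5 equiv), Pd2(dba)3 (2.5 mol %), [HP(t-Bu)3]BF4 (10 mol %), Cy2NMe (1.5 equiv), 1,4-dioxane, 80 °C
Reagents that add atoms: none
Why: Mizoroki–Heck reaction: oxidative addition of zerovalent palladium/P(t-Bu)3 to the remaining C5–Br bond, syn-insertion of the terminal alkene of 6 with aryl transfer to the CH2 carbon and syn-β-hydride elimination should give the E-stilbene, with the hindered amine base sparing the lactone.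

Step 9
Reactants: 13 the tris-silyl ether of step 8
Product: 14 (4R)-7-hydroxy-4-(4-hydroxy-3-methoxyphenyl)-5-[(E)-2-(4-hydroxy-3-methoxyphenyl)ethenyl]-3,4-dihydro-2H-chromen-2-one (CNP0277187.1)
Conditions: Bu4NF (3.6 equiv), AcOH (3.6 equiv), THF, 0 °C, argon, dark
Reagents that add atoms: none
Why: Fluoride-mediated cleavage of the three aryl silyl ethers (desilylation), buffered with acetic acid so that no free phenoxide opens the lactone or is oxidised, and run cold and in the dark to keep the E-stilbene and the C4 stereocentre intact.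

**Compound list**

1 | 3,5-dibromophenol | Oc1cc(Br)cc(Br)c1 | starting material
2 | (3,5-dibromophenoxy)triisopropylsilane | CC(C)[Si](Oc1cc(Br)cc(Br)c1)(C(C)C)C(C)C | intermediate
3 | [2,6-dibromo-4-(triisopropylsilyloxy)phenyl]lithium | [Li]c1c(Br)cc(O[Si](C(C)C)(C(C)C)C(C)C)cc1Br | intermediate (not isolated)
4 | (3,5-dibromo-4-iodophenoxy)triisopropylsilane | Ic1c(Br)cc(O[Si](C(C)C)(C(C)C)C(C)C)cc1Br | intermediate
5 | 2-methoxy-4-vinylphenol | C=Cc1ccc(O)c(OC)c1 | starting material
6 | (4-ethenyl-2-methoxyphenoxy)triisopropylsilane | C=Cc1ccc(O[Si](C(C)C)(C(C)C)C(C)C)c(OC)c1 | intermediate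
7 | 2-{(2R)-2-[2,6-dibromo-4-(triisopropylsilyloxy)phenyl]-2-[3-methoxy-4-(triisopropylsilyloxy)phenyl]ethyl}-4,4,5,5-tetramethyl-1,3,2-dioxaborolane | CC1(C)OB(C[C@H](c2ccc(O[Si](C(C)C)(C(C)C)C(C)C)c(OC)c2)c2c(Br)cc(O[Si](C(C)C)(C(C)C)C(C)C)cc2Br)OC1(C)C | intermediate
8 | (2R)-2-[2,6-dibromo-4-(triisopropylsilyloxy)phenyl]-2-[3-methoxy-4-(triisopropylsilyloxy)phenyl]ethan-1-ol | OC[C@H](c1ccc(O[Si](C(C)C)(C(C)C)C(C)C)c(OC)c1)c1c(Br)cc(O[Si](C(C)C)(C(C)C)C(C)C)cc1Br | intermediate
9 | {3,5-dibromo-4-[(1R)-2-iodo-1-[3-methoxy-4-(triisopropylsilyloxy)phenyl]ethyl]phenoxy}triisopropylsilane | IC[C@H](c1ccc(O[Si](C(C)C)(C(C)C)C(C)C)c(OC)c1)c1c(Br)cc(O[Si](C(C)C)(C(C)C)C(C)C)cc1Br | intermediate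
10 | {(2R)-2-[2,6-dibromo-4-(triisopropylsilyloxy)phenyl]-2-[3-methoxy-4-(triisopropylsilyloxy)phenyl]ethyl}zinc iodide | I[Zn]C[C@H](c1ccc(O[Si](C(C)C)(C(C)C)C(C)C)c(OC)c1)c1c(Br)cc(O[Si](C(C)C)(C(C)C)C(C)C)cc1Br | intermediate (not isolated)
11 | iodozinc (3R)-3-[2,6-dibromo-4-(triisopropylsilyloxy)phenyl]-3-[3-methoxy-4-(triisopropylsilyloxy)phenyl]propanoate | O=C(C[C@H](c1ccc(O[Si](C(C)C)(C(C)C)C(C)C)c(OC)c1)c1c(Br)cc(O[Si](C(C)C)(C(C)C)C(C)C)cc1Br)O[Zn]I | intermediate (not isolated)
12 | (4R)-5-bromo-4-[3-methoxy-4-(triisopropylsilyloxy)phenyl]-7-(triisopropylsilyloxy)-3,4-dihydro-2H-chromen-2-one | O=C1C[C@H](c2ccc(O[Si](C(C)C)(C(C)C)C(C)C)c(OC)c2)c2c(Br)cc(O[Si](C(C)C)(C(C)C)C(C)C)cc2O1 | intermediate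
13 | (4R)-4-[3-methoxy-4-(triisopropylsilyloxy)phenyl]-5-{(E)-2-[3-methoxy-4-(triisopropylsilyloxy)phenyl]ethenyl}-7-(triisopropylsilyloxy)-3,4-dihydro-2H-chromen-2-one | O=C1C[C@H](c2ccc(O[Si](C(C)C)(C(C)C)C(C)C)c(OC)c2)c2c(/C=C/c3ccc(O[Si](C(C)C)(C(C)C)C(C)C)c(OC)c3)cc(O[Si](C(C)C)(C(C)C)C(C)C)cc2O1 | intermediate
14 | (4R)-7-hydroxy-4-(4-hydroxy-3-methoxyphenyl)-5-[(E)-2-(4-hydroxy-3-methoxyphenyl)ethenyl]-3,4-dihydro-2H-chromen-2-one | COc1cc(/C=C/c2cc(O)cc3c2[C@@H](c2ccc(O)c(OC)c2)CC(=O)O3)ccc1O | target

**Step count and risks**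

Total step count: 9. Longest linear sequence: 8 (steps 1, 2, 4, 5, 6, 7, 8, 9).

Steps most likely to fail:

1. Step 7 (proposed new method). The copper-mediated C–O coupling may not turn over on the hindered, electron-rich C8a–Br bond, so that the sequence stalls at the zinc carboxylate, or the alkylzinc may be protonated before it captures CO2. The fallback uses known chemistry and makes the O1–C8a bond by aryl migration to oxygen instead of C–O coupling. It sets out from 9: zinc insertion (Zn, LiCl, THF) and the known LiCl/DMF-promoted carboxylation of the alkylzinc iodide with CO2, with HCl work-up, should give (3R)-3-[2,6-dibromo-4-(triisopropylsilyloxy)phenyl]-3-[3-methoxy-4-(triisopropylsilyloxy)phenyl]propanoic acid F1. Parham cycliacylation (n-BuLi, 2.05 equiv, THF, −100 °C; bromine–lithium exchange at one of the two equivalent bromines and 5-exo attack on the lithium carboxylate) should give (3R)-4-bromo-3-[3-methoxy-4-(triisopropylsilyloxy)phenyl]-6-(triisopropylsilyloxy)-2,3-dihydro-1H-inden-1-one F2. Baeyer–Villiger oxidation (mCPBA, NaHCO3, CH2Cl2), with migration of the aryl carbon as usual for 1-indanones, inserts oxygen between C2 and C8a and comes back to the route at 12.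

2. Step 4. Transfer of the secondary benzylic copper to the doubly ortho-brominated arylpalladium may be slow, which would allow protodecupration, borylation of the aryl iodide or erosion of the enantiomeric purity. The fallback sets the stereocentre by hydride delivery to a preformed 1,1-diarylethylene. It sets out from 2, which is lithiated to 3 as in step 2, transmetalated with CeCl3 and added to 1-[3-methoxy-4-(triisopropylsilyloxy)phenyl]ethan-1-one F3 (made from commercial acetovanillone with TIPSCl and imidazole) to give rac-1-[2,6-dibromo-4-(triisopropylsilyloxy)phenyl]-1-[3-methoxy-4-(triisopropylsilyloxy)phenyl]ethan-1-ol F4. Dehydration (TsOH cat., toluene, 40 °C) should give {3,5-dibromo-4-[1-[3-methoxy-4-(triisopropylsilyloxy)phenyl]ethenyl]phenoxy}triisopropylsilane F5. CuH-catalysed enantioselective anti-Markovnikov hydroboration (CuCl, (R)- or (S)-DTBM-SEGPHOS, NaOt-Bu cat., HBpin, toluene), in which the dibromoaryl ring, twisted out of the alkene plane, acts as the large substituent, comes back to the route at 7.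

3. Step 8. Insertion and β-hydride elimination at the crowded C5 position may be sluggish with the electron-rich styrene, leading to hydrodebromination, some branched 1,1-diarylalkene, or opening of the lactone by the amine on prolonged heating. The fallback fixes the E geometry in the coupling partner. It sets out from 6: cross-metathesis with 4,4,5,5-tetramethyl-2-vinyl-1,3,2-dioxaborolane (second-generation Grubbs catalyst RuCl2(=CHPh)(H2IMes)(PCy3), CH2Cl2, 40 °C) should give 2-{(E)-2-[3-methoxy-4-(triisopropylsilyloxy)phenyl]ethenyl}-4,4,5,5-tetramethyl-1,3,2-dioxaborolane F6. Suzuki–Miyaura coupling of F6 with 12 (Pd(OAc)2/SPhos, CsF, 1,4-dioxane, 60 °C, anhydrous) comes back to the route at 13.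

Further compounds
F1 | step 7 | (3R)-3-[2,6-dibromo-4-(triisopropylsilyloxy)phenyl]-3-[3-methoxy-4-(triisopropylsilyloxy)phenyl]propanoic acid | O=C(O)C[C@H](c1ccc(O[Si](C(C)C)(C(C)C)C(C)C)c(OC)c1)c1c(Br)cc(O[Si](C(C)C)(C(C)C)C(C)C)cc1Br
F2 | step 7 | (3R)-4-bromo-3-[3-methoxy-4-(triisopropylsilyloxy)phenyl]-6-(triisopropylsilyloxy)-2,3-dihydro-1H-inden-1-one | O=C1C[C@H](c2ccc(O[Si](C(C)C)(C(C)C)C(C)C)c(OC)c2)c2c(Br)cc(O[Si](C(C)C)(C(C)C)C(C)C)cc21
F3 | step 4 | 1-[3-methoxy-4-(triisopropylsilyloxy)phenyl]ethan-1-one | CC(=O)c1ccc(O[Si](C(C)C)(C(C)C)C(C)C)c(OC)c1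
F4 | step 4 | rac-1-[2,6-dibromo-4-(triisopropylsilyloxy)phenyl]-1-[3-methoxy-4-(triisopropylsilyloxy)phenyl]ethan-1-ol | CC(O)(c1ccc(O[Si](C(C)C)(C(C)C)C(C)C)c(OC)c1)c1c(Br)cc(O[Si](C(C)C)(C(C)C)C(C)C)cc1Br
F5 | step 4 | {3,5-dibromo-4-[1-[3-methoxy-4-(triisopropylsilyloxy)phenyl]ethenyl]phenoxy}triisopropylsilane | C=C(c1ccc(O[Si](C(C)C)(C(C)C)C(C)C)c(OC)c1)c1c(Br)cc(O[Si](C(C)C)(C(C)C)C(C)C)cc1Br
F6 | step 8 | 2-{(E)-2-[3-methoxy-4-(triisopropylsilyloxy)phenyl]ethenyl}-4,4,5,5-tetramethyl-1,3,2-dioxaborolane | CC1(C)OB(/C=C/c2ccc(O[Si](C(C)C)(C(C)C)C(C)C)c(OC)c2)OC1(C)C
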